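## The problem

The target 22 is a 3β-bromolabdane in which C15 is tied back to the 8α-oxygen. A trans-decalin (rings A and B) therefore carries a trans-fused oxocane (ring C: C8, C9, C11, C12, C13, C14, C15, O) with a cis-13,14-epoxide. Of the seven stereocentres, C5, C8, C9 and C10 are those of the labdane diol sclareol, so only C3, C13 and C14 have to be made. The C3 bromide is equatorial and neopentyl (next to the C4 gem-dimethyl group). It cannot be introduced by substitution and must arise by delivering hydrogen to C3 from the axial α face of a bromine-bearing sp2 or radical centre. The decalin can control C3 in this way, and through the conformation of ring C it can control the face of a C13=C14 alkene; nothing else in the molecule can set the epoxide. The O–C8 bond sits on a fully substituted carbon, so the oxygen must be the nucleophile toward C15. Any electrophilic carbon at C12 or C13 is captured by the same hydroxyl in a five- or six-membered ring. The epoxide, the tertiary ether, the secondary bromide (low-valent metals, hydrogenolysis) and any diazo intermediate (acid) limit the reagents that can be used late. The key step rests on one feature: O–C15 joins the hindered oxygen to a primary carbon flanking C14. With a ketone at C14, C15 can be a diazo-derived carbenoid, and the 8α-hydroxyl, held gauche to C11 on ring B, can capture it.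

## Retrosynthesis

**22 ⇒ 21.** Both C–O bonds of the epoxide are cut, leaving the Z-alkene 21, which is the only alkene geometry ring C allows. One syn addition then sets C13 and C14 together. Closing the epoxide from a diol would need the two centres set separately. The forward step needs the peracid to attack one face. The β face of ring B is blocked by the 8β- and 10β-methyl groups, so C11–C12 should turn down past H-9 and ring C should fold under ring B. Hand models of these folded conformers place H-9 over the inner face of the alkene, and the exposed face is the one that leads to the (13R,14S) epoxide. This is a prediction from models, and a bromohydrin fallback is kept for the other face.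

**21 ⇒ 18 ⇒ 17.** The ring alkene and the C13 methyl group are traced to the allylic alcohol 18 by a reductive 1,3-transposition, and 18 to the α-methylene ketone 17. The C14 carbonyl is kept because it makes C15 a carbenoid carbon in the preceding step. The exocyclic methylene keeps C13 free of a stereocentre and of enolisable hydrogens. The forward steps are a 1,2-reduction and a Mitsunobu displacement by a sulfonylhydrazide; the C14 configuration is irrelevant.

**17 ⇒ 16.** The O–C15 bond is cut, opening ring C to the diazo ketone 16. Cutting C8–O is not available at a tertiary centre. Cutting a C–C bond of ring C would leave the hindered ether bond still to be made. The precursor is a labdane with an intact chain and a free 8α-hydroxyl. The forward reaction must favour O–H insertion over insertion into C–H bonds of the chain.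

**16 ⇒ 14.** The diazo group is removed to give the methyl enone 14. The forward step is a detrifluoroacetylative diazo transfer. This is the method suited to α'-diazo enones, because acylation of diazomethane by an acryloyl chloride is spoiled by dipolar cycloaddition.

**14 ⇒ 11 + 12.** The C13–C14 bond is cut to give the enol triflate 11 and the stannane 12 as an acetyl anion equivalent. 11 comes from the methyl ketone 9 through its silyl ether 10. The alternative of alkylating a β-keto ester with a C12 electrophile and then methylenating was set aside. A leaving group at C12, four atoms from the 8α-oxygen, closes the tetrahydrofuran ring, and protecting the hindered alcohol before unmasking C12 costs several steps. A ketone at C13 has no such problem and lies one step from the natural side chain.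

**9 ⇒ 8 ⇒ 6.** The C2–H and C3–H bonds are cut to the alkenyl bromide 8, to be hydrogenated by hydrogen-atom transfer. The C13 ketone is traced to the vinyl carbinol of 6 by cleaving C13–C14 and C14–C15. The vinyl carbinol masks the C13 ketone while the C3 ketone alone is converted to the bromide. It must be cleaved before the radical hydrogenation, which would otherwise reduce the vinyl group.

**6 ⇒ 4 ⇒ 3 ⇒ 2 ⇒ 1.** The alkenyl bromide comes from the hydrazone 4 of ketone 3, the ketone from alcohol 2, and 2 from commercial sclareol 1 by enzymatic hydroxylation of C3. Chemical C–H oxidants prefer the less hindered C2 and would attack the vinyl group. A bromonium-initiated polyene cyclisation would give the bromide directly, but not as a single enantiomer with the oxygenation needed here.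

## Roads not taken

**Alternative 1:** Rings A and B are cut together at C5–C10 and C8–C9. Forward, the acyclic trienal A1 (an (8E,10Z)-silyl dienol ether tethered to an E-enal) undergoes an intramolecular Diels–Alder reaction under a chiral Lewis acid to give A2.
- Merits: four stereocentres (C5, C8, C9, C10) and both carbocycles form in one catalytic step. There is no dependence on a natural diterpene or an enzyme, and the C3 ketone is already in place for the bromide.
- Weak points: the dienophile is β,β-disubstituted and the diene terminus is fully substituted, so the quaternary C10 and the tertiary ether C8 form in the same crowded transition state. The Z-geometry of the silyl dienol ether and the enantiofacial control would both need development. After A2 the route still needs alkene reduction, the bromide sequence, and the whole C12–C16 chain built from the C11 aldehyde next to a masked 8α-oxygen.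
- Comparison: this road is better as a de novo synthesis and is more flexible for analogues. The chosen plan takes the four decalin centres and the full C20 chain from 1, and is far shorter.

**Alternative 2:** Ring B is cut at C9–C10. Forward, Fe(acac)3 and PhSiH3 deliver a hydrogen atom to the exocyclic methylene of the bromocyclohexane enoate A3, and the tertiary C10 radical adds 6-exo to C9 to give A4.
- Merits: the quaternary C10 centre is formed by a mild radical conjugate addition that tolerates the bromide and the free alcohol, and no biocatalyst is needed.
- Weak points: A3 already contains C3, C5 and C8, so the neopentyl bromide problem and a remote tertiary carbinol must be solved on a monocyclic precursor. The ring fusion and C9 depend on the cyclisation transition state. A4 ends with C12 as an ester beside the 8α-hydroxyl, the arrangement that lactonises or closes a tetrahydrofuran once C12 is made electrophilic, and four carbons are still missing.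
- Comparison: this road avoids the enzyme. The chosen plan avoids building the decalin at all and never places an electrophile at C12.

**Alternative 3:** Ring C is cut at C11=C12. Forward, the diene A5 (a vinyl group on C9 and a vinyl group on epoxide carbon C13) undergoes ring-closing metathesis with the second-generation Grubbs catalyst to give A6, and diimide then reduces the new alkene to 22.
- Merits: the epoxide configuration can be set by reagent control on an acyclic fragment before ring closure. This is better than the substrate-controlled last step of the chosen plan, and it avoids diazo chemistry.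
- Weak points: A5 requires the ether bond between the hindered tertiary 8α-oxygen and an epoxy-carbinyl carbon, a Williamson reaction that is poor for a tertiary alkoxide and invites epoxide opening. Both alkenes are neopentyl-type, so the eight-membered closure would be slow, and vinyl epoxides are sensitive to ruthenium species. The C9 vinyl group also requires degrading the natural side chain.
- Comparison: this road wins on epoxide control. The chosen plan forms the hindered C8–O–C15 linkage by addition of oxygen to a carbenoid, which is insensitive to hindrance, and covers the epoxide face with a bromohydrin fallback.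

Key step: step 11

Assumption: commercial (−)-sclareol is the (13R)-8α,13-diol with the decalin configuration of the target, and a C3-selective P450 BM3 variant of the kind known to hydroxylate sclareol and sclareolide is available as a lysate.

## Route

Step 1
Reactants: 1 (−)-sclareol [(13R)-labd-14-ene-8α,13-diol]
Product: 2 (13R)-labd-14-ene-3β,8α,13-triol (3β-hydroxysclareol)
Conditions: engineered cytochrome P450 BM3 variant (heme-iron monooxygenase, clarified E. coli lysate), NADP+ (cat.), glucose, glucose dehydrogenase, air, KPi buffer pH 8.0, DMSO (cosolvent), 25 °C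
Reagents that add atoms: dioxygen, O=O
Why: Enzymatic C–H hydroxylation; engineered BM3 variants are known to oxidise the C3 methylene of sclareol and sclareolide, a site chemical oxidants pass over in favour of C2; the 3β alcohol is expected but its configuration is erased in step 2.

Step 2
Reactants: 2 (13R)-labd-14-ene-3β,8α,13-triol
Product: 3 (13R)-8α,13-dihydroxylabd-14-en-3-one (3-oxosclareol)
Conditions: Dess–Martin periodinane, NaHCO3, CH2Cl2, 0 °C to rt
Reagents that add atoms: none
Why: Dess–Martin oxidation of the only secondary alcohol; the two tertiary alcohols and the vinyl group are inert.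

Step 3
Reactants: 3 (13R)-8α,13-dihydroxylabd-14-en-3-one
Product: 4 (13R)-3-hydrazinylidenelabd-14-ene-8α,13-diol (hydrazone of 3)
Conditions: N2H4·H2O (excess), Et3N, EtOH, 80 °C
Reagents that add atoms: hydrazine, NN
Why: Hydrazone formation at the single carbonyl group; excess hydrazine suppresses azine formation at this hindered ketone.

Step 4
Reactants: 4 (13R)-3-hydrazinylidenelabd-14-ene-8α,13-diol
Product: 6 (13R)-3-bromolabda-2,14-diene-8α,13-diol, via 3-diazo compound 5 (not isolated)
Conditions: NBS (2.2 equiv), pyridine, 0 °C (hydrazone added to the NBS solution)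
Reagents that add atoms: N-bromosuccinimide, O=C1CCC(=O)N1Br
Why: Barton vinyl halide synthesis: oxidation of the hydrazone gives diazoalkane 5, whose bromination and loss of N2 and the C2 proton give the alkenyl bromide; C4 is quaternary so only the Δ2 isomer can form, and the hydrazone should be consumed faster than the isolated alkene is attacked.

Step 5
Reactants: 6 (13R)-3-bromolabda-2,14-diene-8α,13-diol
Product: 8 3-bromo-8α-hydroxy-14,15-dinorlabd-2-en-13-one, via 13,14,15-triol 7 (not isolated)
Conditions: OsO4 (2 mol %), NaIO4 (4 equiv), 2,6-lutidine, dioxane–H2O (3:1), rt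
Reagents that add atoms: none
Why: Johnson–Lemieux oxidation: the monosubstituted alkene is dihydroxylated much faster than the hindered, electron-poor bromoalkene, and periodate cleaves both C–C bonds of the 13,14,15-triol unit of 7, leaving the C13 oxygen as the ketone; lutidine keeps the δ-hydroxy ketone from cyclodehydrating.

Step 6
Reactants: 8 3-bromo-8α-hydroxy-14,15-dinorlabd-2-en-13-one
Product: 9 3β-bromo-8α-hydroxy-14,15-dinorlabdan-13-one
Conditions: Mn(dpm)3 (10 mol %), PhSiH3, tBuOOH, iPrOH, 22 °C, degassed
Reagents that add atoms: none
Why: Mukaiyama-type hydrogen-atom-transfer hydrogenation, known for alkenyl halides: the manganese hydride delivers H• to C2 to give the more substituted α-bromo radical at C3, which should take the second hydrogen on the axial α face (as small hydride donors do at C3 of 4,4-dimethyl-5α systems), leaving bromine equatorial (3β); no low-valent metal is present to insert into the C–Br bond.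

Step 7
Reactants: 9 3β-bromo-8α-hydroxy-14,15-dinorlabdan-13-one
Product: 10 3β-bromo-8α-(trimethylsilyloxy)-14,15-dinorlabdan-13-one
Conditions: N-(trimethylsilyl)imidazole, CH2Cl2, rt
Reagents that add atoms: N-(trimethylsilyl)imidazole, C[Si](C)(C)n1ccnc1
Why: Silylation of the hindered tertiary alcohol by a strong neutral TMS donor that does not enolise the ketone; it stops the alkoxide from adding to C13 or being triflated in step 8.

Step 8
Reactants: 10 3β-bromo-8α-(trimethylsilyloxy)-14,15-dinorlabdan-13-one
Product: 11 3β-bromo-8α-(trimethylsilyloxy)-14,15-dinorlabd-13(16)-en-13-yl trifluoromethanesulfonate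
Conditions: KHMDS, THF, −78 °C; PhNTf2, −78 to 0 °C
Reagents that add atoms: N-phenylbis(trifluoromethanesulfonimide), O=S(=O)(N(c1ccccc1)S(=O)(=O)C(F)(F)F)C(F)(F)F
Why: Kinetic enolate formation at the methyl group of a methyl ketone followed by O-triflation; the equatorial bromide has no anti-periplanar hydrogen, so E2 loss of HBr is not expected at −78 °C.

Step 9
Reactants: 11 3β-bromo-8α-(trimethylsilyloxy)-14,15-dinorlabd-13(16)-en-13-yl trifluoromethanesulfonate; 12 tributyl(1-ethoxyvinyl)stannane
Product: 14 3β-bromo-8α-hydroxylabd-13(16)-en-14-one, via 2-ethoxydiene 13 (not isolated)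
Conditions: Pd(PPh3)4 (5 mol %), LiCl, THF, 65 °C; then 1 M HCl, THF, 0 °C to rt
Reagents that add atoms: water, O
Why: Stille coupling of the enol triflate with the acetyl anion equivalent 12 forms C13–C14; dilute acid hydrolyses the 2-ethoxydiene 13 at its enol ether terminus to the methyl enone and removes the TMS ether; the neopentyl secondary bromide does not add oxidatively to zerovalent palladium under these conditions.

Step 10
Reactants: 14 3β-bromo-8α-hydroxylabd-13(16)-en-14-one
Product: 16 3β-bromo-15-diazo-8α-hydroxylabd-13(16)-en-14-one, via trifluoroacetyl diketone 15 (not isolated)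
Conditions: LiHMDS (2.2 equiv), THF, −78 °C; CF3CO2CH2CF3; then MsN3, Et3N, H2O, MeCN, rt
Reagents that add atoms: methanesulfonyl azide, CS(=O)(=O)N=[N+]=[N-]
Why: Detrifluoroacetylative diazo transfer, the standard entry to α'-diazo enones: the kinetic C15 enolate (the second equivalent of base covers the 8-alkoxide) is trifluoroacetylated to 15, and the activated diketone accepts N2 from the sulfonyl azide with loss of the trifluoroacetyl group; any 8-O-trifluoroacetate is cleaved in the aqueous triethylamine.

Step 11
Reactants: 16 3β-bromo-15-diazo-8α-hydroxylabd-13(16)-en-14-one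
Product: 17 3β-bromo-8α,15-epoxylabd-13(16)-en-14-one
Conditions: Rh2(OAc)4 (2 mol %), CH2Cl2, 40 °C, slow addition of 16 by syringe pump (final 0.005 M), dry conditions
Reagents that add atoms: none
Why: Rh2(OAc)4 expels N2 from the diazo carbon to give an electrophilic rhodium carbenoid at C15; a lone pair of the 8α-hydroxyl adds to it, and the resulting oxonium ylide collapses by proton transfer to C15 with release of the catalyst (net O–H insertion). The closest known reaction type is the dirhodium-catalysed intramolecular O–H insertion of ω-hydroxy diazo ketones to seven- and eight-membered 3-oxo cyclic ethers. Ring C closes by O–C15 bond formation through an eight-membered transition state in which the attacked carbene carbon keeps its bond to rhodium outside the ring (an 8-exo mode). No stereocentre is formed: C15 becomes CH2, C13 stays sp2, and C8 and C9 are untouched. The step needs O–H insertion to beat insertion into the C11–H bond (five-membered ring), carbene dimerisation and capture by water. The substrate helps because the equatorial 8α-oxygen and the equatorial C11 are held gauche on ring B, so the chain starts next to the hydroxyl, and the sp2 atoms C13 and C14 remove transannular hydrogens from the forming ring. Heteroatom lone pairs also capture acceptor carbenoids faster than unactivated C–H bonds, and addition to oxygen is not a substitution at carbon, so the tertiary, hindered nature of C8 should cost little. Slow addition at high dilution suppresses dimerisation.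

Step 12
Reactants: 17 3β-bromo-8α,15-epoxylabd-13(16)-en-14-one
Product: 18 (14ξ)-3β-bromo-8α,15-epoxylabd-13(16)-en-14-ol
Conditions: NaBH4, CeCl3·7H2O, MeOH, −78 to 0 °C
Reagents that add atoms: none
Why: Luche reduction gives clean 1,2-reduction of the α-methylene ketone; the new C14 centre is not controlled and need not be, since it is removed in step 13.

Step 13
Reactants: 18 (14ξ)-3β-bromo-8α,15-epoxylabd-13(16)-en-14-ol
Product: 21 (13Z)-3β-bromo-8α,15-epoxylabd-13-ene, via N-alkyl sulfonylhydrazide 19 (not isolated), via allylic diazene 20 (not isolated)
Conditions: 2-nitrobenzenesulfonylhydrazide (NBSH), PPh3, DEAD, N-methylmorpholine, −30 °C; then 23 °C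
Reagents that add atoms: none
Why: Reductive 1,3-transposition of an allylic alcohol: Mitsunobu displacement at C14 gives 19, loss of 2-nitrobenzenesulfinic acid on warming gives the monoalkyl diazene 20, and its retro-ene loss of N2 delivers hydrogen to C16 and moves the alkene to C13=C14, which can only be Z in the eight-membered ring; either C14 epimer gives the same product.

Step 14
Reactants: 21 (13Z)-3β-bromo-8α,15-epoxylabd-13-ene
Product: 22 (13R,14S)-3β-bromo-8α,15:13,14-diepoxylabdane (target, CNP0311742.2)
Conditions: mCPBA, NaHCO3, CH2Cl2, 0 °C
Reagents that add atoms: 3-chloroperbenzoic acid, O=C(OO)c1cccc(Cl)c1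
Why: Prilezhaev epoxidation of the only alkene; syn addition to the Z-alkene sets C13 and C14 together as the cis epoxide, and attack on the peripheral face of the folded oxocene (inner face covered by H-9 and the underside of ring B) should give the (13R,14S) isomer; the buffer protects the epoxide.

## Compound list

1 | (−)-sclareol, (13R)-labd-14-ene-8α,13-diol | CC1(C)CCC[C@]2(C)[C@@H](CC[C@@](C)(O)C=C)[C@](C)(O)CC[C@@H]12 | starting material
2 | (13R)-labd-14-ene-3β,8α,13-triol | CC1(C)[C@@H](O)CC[C@]2(C)[C@@H](CC[C@@](C)(O)C=C)[C@](C)(O)CC[C@@H]12 | intermediate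
3 | (13R)-8α,13-dihydroxylabd-14-en-3-one | CC1(C)C(=O)CC[C@]2(C)[C@@H](CC[C@@](C)(O)C=C)[C@](C)(O)CC[C@@H]12 | intermediate
4 | (13R)-3-hydrazinylidenelabd-14-ene-8α,13-diol | CC1(C)C(=NN)CC[C@]2(C)[C@@H](CC[C@@](C)(O)C=C)[C@](C)(O)CC[C@@H]12 | intermediate
5 | (13R)-3-diazolabd-14-ene-8α,13-diol | CC1(C)C(=[N+]=[N-])CC[C@]2(C)[C@@H](CC[C@@](C)(O)C=C)[C@](C)(O)CC[C@@H]12 | intermediate (not isolated)
6 | (13R)-3-bromolabda-2,14-diene-8α,13-diol | CC1(C)C(Br)=CC[C@]2(C)[C@@H](CC[C@@](C)(O)C=C)[C@](C)(O)CC[C@@H]12 | intermediate
7 | (13R,14ξ)-3-bromolabd-2-ene-8α,13,14,15-tetrol | CC1(C)C(Br)=CC[C@]2(C)[C@@H](CC[C@@](C)(O)C(O)CO)[C@](C)(O)CC[C@@H]12 | intermediate (not isolated)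
8 | 3-bromo-8α-hydroxy-14,15-dinorlabd-2-en-13-one | CC1(C)C(Br)=CC[C@]2(C)[C@@H](CCC(C)=O)[C@](C)(O)CC[C@@H]12 | intermediate
9 | 3β-bromo-8α-hydroxy-14,15-dinorlabdan-13-one | CC1(C)[C@@H](Br)CC[C@]2(C)[C@@H](CCC(C)=O)[C@](C)(O)CC[C@@H]12 | intermediate
10 | 3β-bromo-8α-(trimethylsilyloxy)-14,15-dinorlabdan-13-one | CC1(C)[C@@H](Br)CC[C@]2(C)[C@@H](CCC(C)=O)[C@](C)(O[Si](C)(C)C)CC[C@@H]12 | intermediate
11 | 3β-bromo-8α-(trimethylsilyloxy)-14,15-dinorlabd-13(16)-en-13-yl trifluoromethanesulfonate | CC1(C)[C@@H](Br)CC[C@]2(C)[C@@H](CCC(=C)OS(=O)(=O)C(F)(F)F)[C@](C)(O[Si](C)(C)C)CC[C@@H]12 | intermediate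
12 | tributyl(1-ethoxyvinyl)stannane | CCCC[Sn](CCCC)(CCCC)C(=C)OCC | starting material
13 | 3β-bromo-14-ethoxy-8α-(trimethylsilyloxy)labda-13(16),14-diene | CC1(C)[C@@H](Br)CC[C@]2(C)[C@@H](CCC(=C)C(=C)OCC)[C@](C)(O[Si](C)(C)C)CC[C@@H]12 | intermediate (not isolated)
14 | 3β-bromo-8α-hydroxylabd-13(16)-en-14-one | CC1(C)[C@@H](Br)CC[C@]2(C)[C@@H](CCC(=C)C(C)=O)[C@](C)(O)CC[C@@H]12 | intermediate
15 | 3β-bromo-8α-hydroxy-15-(trifluoroacetyl)labd-13(16)-en-14-one | CC1(C)[C@@H](Br)CC[C@]2(C)[C@@H](CCC(=C)C(=O)CC(=O)C(F)(F)F)[C@](C)(O)CC[C@@H]12 | intermediate (not isolated)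
16 | 3β-bromo-15-diazo-8α-hydroxylabd-13(16)-en-14-one | CC1(C)[C@@H](Br)CC[C@]2(C)[C@@H](CCC(=C)C(=O)C=[N+]=[N-])[C@](C)(O)CC[C@@H]12 | intermediate
17 | 3β-bromo-8α,15-epoxylabd-13(16)-en-14-one | CC1(C)[C@@H](Br)CC[C@]2(C)[C@H]3CCC(=C)C(=O)CO[C@]3(C)CC[C@@H]12 | intermediate
18 | (14ξ)-3β-bromo-8α,15-epoxylabd-13(16)-en-14-ol | CC1(C)[C@@H](Br)CC[C@]2(C)[C@H]3CCC(=C)C(O)CO[C@]3(C)CC[C@@H]12 | intermediate
19 | N-[3β-bromo-8α,15-epoxylabd-13(16)-en-14-yl]-2-nitrobenzenesulfonohydrazide | CC1(C)[C@@H](Br)CC[C@]2(C)[C@H]3CCC(=C)C(N(N)S(=O)(=O)c4ccccc4[N+](=O)[O-])CO[C@]3(C)CC[C@@H]12 | intermediate (not isolated)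
20 | [3β-bromo-8α,15-epoxylabd-13(16)-en-14-yl]diazene | CC1(C)[C@@H](Br)CC[C@]2(C)[C@H]3CCC(=C)C(N=N)CO[C@]3(C)CC[C@@H]12 | intermediate (not isolated)
21 | (13Z)-3β-bromo-8α,15-epoxylabd-13-ene | CC1(C)[C@@H](Br)CC[C@]2(C)[C@H]3CC/C(C)=C\CO[C@]3(C)CC[C@@H]12 | intermediate
22 | (13R,14S)-3β-bromo-8α,15:13,14-diepoxylabdane | CC1(C)[C@@H](Br)CC[C@]2(C)[C@H]3CC[C@@]4(C)O[C@H]4CO[C@]3(C)CC[C@@H]12 | target

## Step count and least certain steps

Total step count: 14. Longest linear sequence: 14 steps (1 to 22).

**Step 11 (key step).** The carbenoid may insert into the C11–H bond, dimerise or be captured by traces of water faster than it closes an eight-membered ring onto a hindered tertiary hydroxyl. The fallback changes the mechanism to a polar one. Starting from 16, one equivalent of aqueous HBr in Et2O at −20 °C replaces N2 by bromide to give 3β,15-dibromo-8α-hydroxylabd-13(16)-en-14-one F1. Silver-assisted intramolecular etherification (Ag2O, 4 Å sieves, CH2Cl2, rt) then displaces the α-keto bromide with the 8α-hydroxyl and returns to the route at 17.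

**Step 14.** Facial selectivity may be poor or reversed if ring C reacts through an extended rather than a folded conformer. The fallback delivers oxygen to the face opposite the one an electrophile attacks. Starting from 21, NBS in aqueous DME at 0 °C forms the bromonium ion on the exposed face, and water opens it anti at the tertiary C13. When the exposed face is the one the peracid wrongly chose, the product is (13R,14R)-3β,14-dibromo-8α,15-epoxylabdan-13-ol F2. K2CO3 in MeOH closes the epoxide with inversion at C14 and returns to the route at 22.

**Step 13.** The hindered, doubly flanked secondary alcohol may react by SN2' substitution at the methylene terminus or by dehydration instead of direct Mitsunobu displacement. The fallback bypasses the alcohol. Starting from 17, condensation with TsNHNH2 (EtOH, cat. AcOH) gives 3β-bromo-8α,15-epoxylabd-13(16)-en-14-one 4-methylbenzenesulfonylhydrazone F3. Reduction with catecholborane (CHCl3, 0 °C) and then NaOAc·3H2O at reflux forms the same allylic diazene by hydride addition and sulfinate loss, and returns to the route at 21.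

**Step 6.** Bromine may be lost (hydrogen delivery to C3 followed by β-scission, or over-reduction), or hydrogen may be delivered on the equatorial face. The fallback reaches the same α-bromo C3 radical from a different precursor. Starting from 4, CuBr2 and Et3N in MeOH convert the hydrazone into (13R)-3,3-dibromolabd-14-ene-8α,13-diol F4. The conditions of step 5 cleave its side chain to 3,3-dibromo-8α-hydroxy-14,15-dinorlabdan-13-one F5. One equivalent of Bu3SnH with AIBN (benzene, 80 °C) removes a single bromine, the radical taking hydrogen axially, and returns to the route at 9.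

**Step 4.** Azine formation, geminal dibromination or attack of the bromine source on the vinyl group may compete. The fallback avoids electrophilic bromine. Starting from 3, KHMDS (3.3 equiv) and PhNTf2 at −78 °C give (13R)-8α,13-dihydroxylabda-2,14-dien-3-yl trifluoromethanesulfonate F6. Nickel-catalysed triflate-to-bromide exchange (Ni(cod)2 10 mol %, LiBr, DMA–THF, rt) returns to the route at 6.

## Further compounds

F1 | step 11 | 3β,15-dibromo-8α-hydroxylabd-13(16)-en-14-one | CC1(C)[C@@H](Br)CC[C@]2(C)[C@@H](CCC(=C)C(=O)CBr)[C@](C)(O)CC[C@@H]12
F2 | step 14 | (13R,14R)-3β,14-dibromo-8α,15-epoxylabdan-13-ol | CC1(C)[C@@H](Br)CC[C@]2(C)[C@H]3CC[C@@](C)(O)[C@H](Br)CO[C@]3(C)CC[C@@H]12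
F3 | step 13 | 3β-bromo-8α,15-epoxylabd-13(16)-en-14-one 4-methylbenzenesulfonylhydrazone | CC1(C)[C@@H](Br)CC[C@]2(C)[C@H]3CCC(=C)C(=NNS(=O)(=O)c4ccc(C)cc4)CO[C@]3(C)CC[C@@H]12
F4 | step 6 | (13R)-3,3-dibromolabd-14-ene-8α,13-diol | CC1(C)C(Br)(Br)CC[C@]2(C)[C@@H](CC[C@@](C)(O)C=C)[C@](C)(O)CC[C@@H]12
F5 | step 6 | 3,3-dibromo-8α-hydroxy-14,15-dinorlabdan-13-one | CC1(C)C(Br)(Br)CC[C@]2(C)[C@@H](CCC(C)=O)[C@](C)(O)CC[C@@H]12
F6 | step 4 | (13R)-8α,13-dihydroxylabda-2,14-dien-3-yl trifluoromethanesulfonate | CC1(C)C(OS(=O)(=O)C(F)(F)F)=CC[C@]2(C)[C@@H](CC[C@@](C)(O)C=C)[C@](C)(O)CC[C@@H]12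
A1 | alternative 1 | (2E,8E,10Z)-11-(tert-butyldimethylsilyloxy)-3,7,7-trimethyl-6-oxododeca-2,8,10-trienal | O=C/C=C(\C)CCC(=O)C(C)(C)/C=C/C=C(/C)O[Si](C)(C)C(C)(C)C
A2 | alternative 1 | 8α-(tert-butyldimethylsilyloxy)-3-oxodrim-6-en-11-al | CC1(C)C(=O)CC[C@]2(C)[C@@H](C=O)[C@](C)(O[Si](C)(C)C(C)(C)C)C=C[C@@H]12
A3 | alternative 2 | methyl (E)-3β-bromo-8α-hydroxy-9,10-seco-13,14,15,16-tetranorlabda-9(11),10(20)-dien-12-oate | CC1(C)[C@@H](Br)CCC(=C)[C@H]1CC[C@@](C)(O)/C=C/C(=O)OC
A4 | alternative 2 | methyl 3β-bromo-8α-hydroxy-13,14,15,16-tetranorlabdan-12-oate | CC1(C)[C@@H](Br)CC[C@]2(C)[C@@H](CC(=O)OC)[C@](C)(O)CC[C@@H]12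
A5 | alternative 3 | 3β-bromo-8α-{[(2S,3R)-3-methyl-3-vinyloxiran-2-yl]methoxy}-13,14,15,16-tetranorlabd-11-ene | CC1(C)[C@@H](Br)CC[C@]2(C)[C@@H](C=C)[C@](C)(OC[C@@H]3O[C@]3(C)C=C)CC[C@@H]12
A6 | alternative 3 | (11Z,13R,14S)-3β-bromo-8α,15:13,14-diepoxylabd-11-ene | CC1(C)[C@@H](Br)CC[C@]2(C)[C@H]3/C=C\[C@@]4(C)O[C@H]4CO[C@]3(C)CC[C@@H]12
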